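The pyridone ring is disconnected at C4–C4a and N1–C8a (quinolinone numbering). This exploits that C8a is a latent ketone carbon of the carbocyclic ring with C4a as its enamine carbon, that N1–C2–C3–C4 can arrive as one four-atom unit, and that C8, alpha to C8a, can be equilibrated. In one operation a pyrrolidine enamine is C-acylated and an O-methyl oxime nitrogen then closes onto C8a with loss of pyrrolidine, forming the pyridone ring and the target directly. The precursors are the cis enamine 8 of (5S)-2-methoxy-5-octylcyclohexanone and racemic 2-methoxy-3-(methoxyimino)butanoyl chloride 17, which already carries N-methoxy, C2-methyl and C3-methoxy.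

Key step: step 9

Assumption: the sense of induction of the ferrocenyl diphosphine in step 3 (and of BINAP in its fallback) is taken by analogy with cyclohex-2-en-1-one; if the stated ligand enantiomer should give the 5R series, its commercially available mirror image is used.

**Route**

Step 1
Reactants: 1 2-methoxycyclohexan-1-one (racemic)
Product: 3 [(6-methoxycyclohex-1-en-1-yl)oxy]trimethylsilane (racemic), via lithium enolate 2 (not isolated)
Conditions: LiN(i-Pr)2 (1.05 equiv), THF, −78 °C; Me3SiCl, −78 °C → rt
Reagents that add atoms: chlorotrimethylsilane, C[Si](C)(C)Cl
Why: Kinetic enolisation of an α-alkoxy ketone by a hindered lithium amide should remove the accessible α'-CH2 proton instead of the tertiary C–H next to oxygen, and O-silylation fixes this regiochemistry (kinetic silyl enol ether formation).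

Step 2
Reactants: 3 [(6-methoxycyclohex-1-en-1-yl)oxy]trimethylsilane
Product: 4 6-methoxycyclohex-2-en-1-one (racemic)
Conditions: Pd(OAc)2 (1.0 equiv), MeCN, rt
Reagents that add atoms: none
Why: Saegusa–Ito oxidation, in which divalent palladium palladates the former enol carbon and syn β-hydride elimination places the double bond on the side remote from the untouched methoxy group.

Step 3
Reactants: 4 6-methoxycyclohex-2-en-1-one; 5 octylmagnesium bromide (commercial solution in Et2O)
Product: 7 (5S)-2-methoxy-5-octylcyclohexan-1-one (both C2 epimers), via magnesium enolate 6 (not isolated)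
Conditions: CuBr·SMe2 (5 mol %), (R)-1-[(S)-2-(diphenylphosphino)ferrocenyl]ethyldicyclohexylphosphine (Josiphos, 6 mol %), t-BuOMe, −75 °C, n-C8H17MgBr (1.2 equiv) added slowly; aq NH4Cl
Reagents that add atoms: none
Why: Copper-catalysed enantioselective conjugate addition of a Grignard reagent to a cyclic enone, in which the chiral diphosphine–copper complex selects the enone face and so sets C5 as S under catalyst control, while the remote racemic methoxy centre is left uncontrolled because step 4 corrects it.

Step 4
Reactants: 7 (5S)-2-methoxy-5-octylcyclohexan-1-one
Product: 8 1-[(3S,6R)-6-methoxy-3-octylcyclohex-1-en-1-yl]pyrrolidine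
Conditions: pyrrolidine (3 equiv), TsOH·H2O (2 mol %), PhMe, reflux, Dean–Stark, held until the epimer composition is constant; evaporate, use crude
Reagents that add atoms: pyrrolidine, C1CCNC1
Why: Reversible acid-catalysed enamine condensation, in which iminium–enamine tautomerism epimerises the methoxy-bearing carbon and allylic 1,3-strain against the pyrrolidine ring holds that methoxy group pseudoaxial while octyl stays pseudoequatorial, a combination open only to the cis (3S,6R) isomer of the trisubstituted enamine, so the second stereocentre is set under thermodynamic control relative to the fixed octyl centre.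

Step 5
Reactants: 9 methyl methoxyacetate; 10 acetyl chloride
Product: 13 methyl 2-methoxy-3-oxobutanoate (racemic), via lithium ester enolate 11 (not isolated), via lithium keto ester enolate 12 (not isolated)
Conditions: 9 (2.0 equiv), LiN(i-Pr)2 (2.0 equiv), THF, −78 °C; AcCl (1.0 equiv), −78 °C; aq HCl
Reagents that add atoms: none
Why: Crossed Claisen-type C-acylation of a preformed lithium ester enolate by an acid chloride, in which the second equivalent of enolate deprotonates the more acidic β-keto ester as it forms and so prevents a second acylation.

Step 6
Reactants: 13 methyl 2-methoxy-3-oxobutanoate; 14 methoxyamine hydrochloride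
Product: 15 methyl (3E)-2-methoxy-3-(methoxyimino)butanoate (racemic)
Conditions: NaOAc, MeOH, rt
Reagents that add atoms: none
Why: Oxime ether condensation at the ketone carbonyl only, which should favour the E geometry with N–OMe anti to the branched C2 substituent and cannot go on to an isoxazolone because the oxime oxygen is methylated.

Step 7
Reactants: 15 methyl (3E)-2-methoxy-3-(methoxyimino)butanoate
Product: 16 potassium (3E)-2-methoxy-3-(methoxyimino)butanoate
Conditions: KOSiMe3 (1.1 equiv), Et2O, rt; evaporate to dryness
Reagents that add atoms: potassium trimethylsilanolate, C[Si](C)(C)[O-].[K+]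
Why: Anhydrous methyl ester cleavage by a silanolate gives the carboxylate salt directly, so the free β-imino acid, which could decarboxylate, is never generated.

Step 8
Reactants: 16 potassium (3E)-2-methoxy-3-(methoxyimino)butanoate
Product: 17 (3E)-2-methoxy-3-(methoxyimino)butanoyl chloride (racemic)
Conditions: (COCl)2 (1.1 equiv), DMF (cat.), CH2Cl2, 0 °C → rt; filter, evaporate, use at once
Reagents that add atoms: oxalyl chloride, ClC(=O)C(Cl)=O
Why: Acid chloride formation from a carboxylate salt with oxalyl chloride proceeds under neutral conditions, so the oxime ether is not exposed to HCl.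

Step 9
Reactants: 8 1-[(3S,6R)-6-methoxy-3-octylcyclohex-1-en-1-yl]pyrrolidine; 17 (3E)-2-methoxy-3-(methoxyimino)butanoyl chloride
Product: 20 waltherione K [(5S,8R)-1,3,8-trimethoxy-2-methyl-5-octyl-5,6,7,8-tetrahydroquinolin-4(1H)-one], via imidoylketene 18 (not isolated), via acylated enaminone 19 (not isolated)
Conditions: Et3N (3 equiv), PhMe, −20 °C → rt, 17 (1.3 equiv) added slowly; then AcOH, 60 °C
Reagents that add atoms: none
Why: Proposed new method: Et3N dehydrochlorinates 17 to the N-methoxyimidoyl ketene 18, which (like 17 itself) acylates the nucleophilic enamine carbon C4a of 8 to give the vinylogous amide 19; on warming with AcOH the oxime-ether nitrogen, or the N-methoxy-enamine tautomer reached by shift of the doubly activated C3 proton, adds to C8a, pyrrolidine is expelled from the resulting aminal and loss of the C3 proton leaves the aromatic 4-pyridone. The closest known chemistry is Stork C-acylation of enamines, the annulation of enamines by acylketenes to 4-pyranones, and the ring-closing half of the exchange of 4-pyranones with hydroxylamine ethers, but closure of an O-methyl oxime nitrogen onto an enaminone has not been shown. The pyridone ring closes in a 6-exo-trig mode on the C8a iminium tautomer of 19 (equivalently an addition–elimination at the enaminone β-carbon), which is geometrically possible because the E oxime ether points its nitrogen lone pair toward the acyl chain and the acyl and amino groups are necessarily cis on the ring double bond. No stereocentre is formed: the racemic α-carbon of 17 becomes sp2 C3, and C5 and C8 are carried through from 8. The step needs C-acylation at C4a, secured because only the trisubstituted enamine has a CH terminus that can re-form a conjugated enaminone after attack, and it needs retention of the N–O bond, secured because C8a carries pyrrolidine and no hydrogen, so aromatisation can only occur by loss of the amine. Epimerisation at C8 should be limited by the weak acid and moderate temperature.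

**Compound list**

1 | 2-methoxycyclohexan-1-one (racemic) | COC1CCCCC1=O | starting material
2 | lithium 6-methoxycyclohex-1-en-1-olate (racemic) | COC1CCCC=C1[O-].[Li+] | intermediate
3 | [(6-methoxycyclohex-1-en-1-yl)oxy]trimethylsilane (racemic) | COC1CCCC=C1O[Si](C)(C)C | intermediate
4 | 6-methoxycyclohex-2-en-1-one (racemic) | COC1CCC=CC1=O | intermediate
5 | octylmagnesium bromide | CCCCCCCC[Mg]Br | starting material
6 | bromomagnesium (3S)-6-methoxy-3-octylcyclohex-1-en-1-olate (C6 epimers) | CCCCCCCC[C@H]1CCC(OC)C(O[Mg]Br)=C1 | intermediate
7 | (5S)-2-methoxy-5-octylcyclohexan-1-one (C2 epimers) | CCCCCCCC[C@H]1CCC(OC)C(=O)C1 | intermediate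
8 | 1-[(3S,6R)-6-methoxy-3-octylcyclohex-1-en-1-yl]pyrrolidine | CCCCCCCC[C@H]1CC[C@@H](OC)C(N2CCCC2)=C1 | intermediate
9 | methyl methoxyacetate | COCC(=O)OC | starting material
10 | acetyl chloride | CC(Cl)=O | starting material
11 | lithium 1,2-dimethoxyethen-1-olate (lithium enolate of 9) | COC=C(OC)[O-].[Li+] | intermediate
12 | lithium 3,4-dimethoxy-4-oxobut-2-en-2-olate (lithium enolate of 13) | COC(=O)C(OC)=C(C)[O-].[Li+] | intermediate
13 | methyl 2-methoxy-3-oxobutanoate (racemic) | COC(C(C)=O)C(=O)OC | intermediate
14 | methoxyamine hydrochloride | CON.Cl | starting material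
15 | methyl (3E)-2-methoxy-3-(methoxyimino)butanoate (racemic) | CO/N=C(\C)C(OC)C(=O)OC | intermediate
16 | potassium (3E)-2-methoxy-3-(methoxyimino)butanoate (racemic) | CO/N=C(\C)C(OC)C(=O)[O-].[K+] | intermediate
17 | (3E)-2-methoxy-3-(methoxyimino)butanoyl chloride (racemic) | CO/N=C(\C)C(OC)C(Cl)=O | intermediate
18 | (3E)-2-methoxy-3-(methoxyimino)but-1-en-1-one (imidoylketene) | CO/N=C(\C)C(OC)=C=O | intermediate
19 | (3E)-2-methoxy-3-(methoxyimino)-1-[(3R,6S)-3-methoxy-6-octyl-2-(pyrrolidin-1-yl)cyclohex-1-en-1-yl]butan-1-one (C2 epimers of the side chain) | CCCCCCCC[C@H]1CC[C@@H](OC)C(N2CCCC2)=C1C(=O)C(OC)/C(C)=N/OC | intermediate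
20 | waltherione K, (5S,8R)-1,3,8-trimethoxy-2-methyl-5-octyl-5,6,7,8-tetrahydroquinolin-4(1H)-one | CCCCCCCC[C@H]1CC[C@@H](OC)c2c1c(=O)c(OC)c(C)n2OC | target

**Step count and risks**

Total step count: 9. Longest linear sequence: 5 steps (steps 1–4 and 9; the acid chloride branch, steps 5–8 and 9, is equally long).

Steps most likely to fail:

Step 9. The weakly nucleophilic oxime-ether nitrogen may close onto C8a too slowly. The acylated intermediate could then be diverted by hydrolysis, by epimerisation at C8 through iminium–enamine tautomerism, or by N–O cleavage. The fallback uses known chemistry, sets out from 13 (with 8 as partner) and returns at 20. It closes the heterocycle through oxygen first and introduces the N-methoxy unit afterwards by pyranone-to-pyridinone exchange. Keto ester 13 is converted with HC(OMe)3 and catalytic H2SO4 in MeOH into methyl 2,3-dimethoxybut-2-enoate F1. This is cleaved with KOSiMe3 to potassium 2,3-dimethoxybut-2-enoate F2 and turned with (COCl)2 into 2,3-dimethoxybut-2-enoyl chloride F3. Stork acylation of enamine 8 with F3 (pyridine, CH2Cl2, 0 °C) is followed by brief treatment with dilute aqueous HCl. This should hydrolyse the enaminone and let the enol oxygen displace the β-methoxy group by addition–elimination, giving (5S,8R)-3,8-dimethoxy-2-methyl-5-octyl-5,6,7,8-tetrahydro-4H-chromen-4-one F4. Heating F4 with methoxyamine hydrochloride 14 in pyridine/EtOH should then exchange the ring oxygen for N–OMe by ring opening and reclosure, the established behaviour of 4-pyranones toward hydroxylamine and its ethers, and give 20.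

Step 3. Chelation of magnesium between the carbonyl and methoxy oxygens may promote uncatalysed 1,2-addition, and the resident stereocentre of the racemic enone may erode catalyst control in the mismatched pairing. The fallback sets out from 4 and returns at 7. Rhodium-catalysed asymmetric conjugate addition (Hayashi–Miyaura reaction) of (E)-oct-1-en-1-ylboronic acid with [Rh(OH)(cod)]2 and (S)-BINAP in aqueous dioxane at 35 °C runs without a hard organometallic and under strong catalyst control. It should give (5S)-2-methoxy-5-[(1E)-oct-1-en-1-yl]cyclohexan-1-one F5. Hydrogenation of the alkene (H2, Pd/C, EtOAc) then gives 7.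

Step 4. The thermodynamic preference for the cis enamine may be too small, or prolonged heating may cause drift to the tetrasubstituted enamine or loss of methanol. The fallback sets out from 7 and returns at 8. The C2 epimers of 7 are separated by chromatography, and the trans epimer is re-equilibrated with DBU and recycled, to give (2R,5S)-2-methoxy-5-octylcyclohexan-1-one F6. F6 is then condensed with pyrrolidine in the presence of TiCl4 (hexane/PhMe, 0 °C), which scavenges water irreversibly without heating. The configuration at the methoxy carbon is thus carried into 8 under kinetic control instead of being set by equilibration.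

Further compounds
F1 | step 9 | methyl 2,3-dimethoxybut-2-enoate (E/Z mixture) | COC(=O)C(OC)=C(C)OC
F2 | step 9 | potassium 2,3-dimethoxybut-2-enoate | COC(C)=C(OC)C(=O)[O-].[K+]
F3 | step 9 | 2,3-dimethoxybut-2-enoyl chloride | COC(C)=C(OC)C(Cl)=O
F4 | step 9 | (5S,8R)-3,8-dimethoxy-2-methyl-5-octyl-5,6,7,8-tetrahydro-4H-chromen-4-one | CCCCCCCC[C@H]1CC[C@@H](OC)c2c1c(=O)c(OC)c(C)o2
F5 | step 3 | (5S)-2-methoxy-5-[(1E)-oct-1-en-1-yl]cyclohexan-1-one (C2 epimers) | CCCCCC/C=C/[C@H]1CCC(OC)C(=O)C1
F6 | step 4 | (2R,5S)-2-methoxy-5-octylcyclohexan-1-one | CCCCCCCC[C@H]1CC[C@@H](OC)C(=O)C1
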